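## Structural features

Target 18 is a 3-hydroxyisoflavanone. Benzo ring A is fused to the dihydropyranone ring C (O1, the C2 methylene, C3, the C4 ketone, C4a, C8a), and a 2,4-dihydroxyphenyl ring B sits on C3. Ring A is pentasubstituted: the C7 hydroxyl is flanked by 3-methylbut-2-enyl (prenyl) groups at C6 and C8, and only C5 bears hydrogen. C3 is the only stereocentre, a fully substituted carbinol of R configuration (priorities OH > C4 > C2 > C1' of ring B) with no stereogenic neighbour, so its sense must come from a catalyst or reagent.

The fragile groups are: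
- the tertiary benzylic α-ketol (acyloin shift or retro-aldol-type cleavage with base; loss of water across C2–C3 to the isoflavone with acid);
- the two prenyl groups ortho to the C7 phenol (acid-induced chroman formation);
- the electron-rich ring B, whose 2'-hydroxyl is a competing nucleophile.

The real difficulty is twofold: building C3 enantioselectively with three different carbon substituents, and an end game that tells O1 apart from three other phenolic oxygens without acid or strong base. The key step uses the fact that C3 carries an oxygen and lies between the C4 carbonyl and the C2 oxymethylene. A carbene at C3 of an α-diazo deoxybenzoin can take up water (C3–O) and formaldehyde (C2–C3), which leaves only O1–C2 to close ring C.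

The open-chain diol and its diazo precursor were checked against 18: skeleton, substitution pattern and the R descriptor at C3 agree, so no structural correction is needed. One design change is made. O7 is carried as a triisopropylsilyl ether rather than an acetal, so that the last step needs fluoride only and no acid.

## Logic of the disconnections

18 from 17. No skeletal bond is cut; the phenols at O7, O2' and O4' are traced back to three triisopropylsilyl ethers. The free target tolerates neither acid nor strong base, so all remaining protecting groups should fall in one mild operation. The forward step must therefore be a buffered fluoride desilylation.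

17 from 16. The O1–C2 bond is cut. It is the only bond of ring C that can be formed at a primary carbon without touching C3. Cutting it opens ring C to an acyclic diol in which C3 is already complete. The forward etherification requires O1 to be the only free phenol, because a free 2'-oxygen would close a five-membered ether, and requires the phenol to react ahead of the tertiary hydroxyl.

16 from 15. Only the O1–Si bond changes. O1 is distinguished as the single tert-butyldimethylsilyl ether among triisopropylsilyl ethers. The forward step must cleave this one silyl ether selectively and without base strong enough to trigger retro-aldol loss of the C2 unit.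

15 from 13, 14 and water. The C2–C3 and C3–O bonds are cut together. This removes the stereocentre and both heteroatom-bearing carbons in one stroke and reduces the problem to a deoxybenzoin-type diazo ketone plus two one-atom components. The forward step must achieve oxonium ylide formation from water, capture by 14 faster than proton transfer, bond formation at C3 and not at C4, and facial control by a chiral acid.

13 from 12. The C3=N2 unit is traced back to the C3 methylene. The forward diazo transfer needs a base mild enough not to move the O1 silyl group onto the enolate oxygen.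

12 from 11, and 11 from 6 and 10. The C3–C4 bond is cut between the carbonyl carbon (an aldehyde in 6) and the benzylic carbon (the organozinc 10). This splits the molecule into its ring A and ring B halves. The forward addition needs a benzylic nucleophile that can be formed without homocoupling and an alkoxide that does not accept the neighbouring silyl group; a mild oxidation then restores the ketone.

10 from 9, 8, 7 and 1. Only functional groups change (C–Zn, C–Cl, C–OH, CHO, O–Si), so ring B comes from the same dihydroxybenzaldehyde as ring A. The benzylic chloride is reactive and must be used at once.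

6 from 5, 5 from 3 and 4, 3 from 2, 2 from 1. The two aryl–CH2 bonds to the prenyl groups at C6 and C8 are cut, then the two C–I bonds. Direct C-prenylation of a resorcinol is unselective, whereas iodination goes cleanly to the two activated positions and cross-coupling places the prenyl groups exactly there. The coupling must transfer the prenyl group through its CH2 terminus, and the two silylations must distinguish the free from the chelated phenol.

## Other disconnections considered

Alternative 1: The cut is C4–C4a. The precursor A1 is a 3-hydroxybenzofuran-2-one in which the 2'-oxygen of ring B acylates C4, C3 already carries its hydroxyl, and the C2 methylene is ether-linked through O1 to a ring A aryl bromide. Bromine–lithium exchange at C4a would let the aryllithium attack the lactone carbonyl (6-exo-trig); collapse of the adduct expels the 2'-phenoxide and gives chromanone A2.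
- In its favour: the lactone is at once acyl donor and protecting group for O2', so ring B is differentiated for free. The ketone and ring C arise in one polar, well-understood step. C3 is set beforehand by established chemistry.
- Against it here: the O1–C2 ether must be made by substitution at a neopentyl-type carbon with a 2,6-disubstituted phenol. The tertiary hydroxyl must be carried as an alkoxide or protected. Ring A needs a bromine kept through two prenylations. The acetal at O7 and O4' in A2 calls for an acidic last step on a molecule that can dehydrate to the isoflavone.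
- Comparison: structurally both plans pivot on C3, but this one still has to find a separate enantioselective entry to the quaternary carbinol. On mechanistic precedent of the key step it is the better of the two. On step economy and on the end game it is judged the weaker.

Alternative 2: The cuts are C3–C4 and the O1–C2 acyl bond of a dihydrocoumarin. The o-quinone methide released from sulfone A3 by Cs2CO3 and the aryl(alkoxy)ketene released from acid chloride A4 would combine under a chiral triazolium-derived N-heterocyclic carbene to give lactone A5.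
- In its favour: ring closure and the quaternary stereocentre come from one catalytic step of a reaction class with good enantiocontrol for disubstituted ketenes. The fragments are simple, and the bromines allow late prenylation.
- Against it here: A5 has its carbonyl at C2 and a methylene at C4. A transposition is needed: lactone to cyclic ether, then benzylic oxidation at C4. That oxidation cannot be run with prenyl groups present, so two cross-couplings, an oxidative ether cleavage and an acidic acetal removal all follow. An alkoxy-substituted ketene is also an untested partner.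
- Comparison: on stereocontrol precedent and on avoiding diazo compounds it is the equal or the better of the chosen plan. On structure it builds the wrong oxidation pattern, and on step economy it is clearly longer after the key step.

Alternative 3: The cuts are C4–C4a and O1–C2. In ester A6 a ring A bromophenol is acylated by a 2-aryloxirane-2-carboxylic acid. Bromine–lithium exchange would trigger an anionic Fries acyl shift (C4–C4a), and the released O1 phenoxide would open the epoxide at its CH2 carbon to give chromanone A7.
- In its favour: two ring bonds form in one cascade. C3 is carried unchanged from the epoxide because the phenoxide attacks the methylene carbon. Neither a selective desilylation nor a Mitsunobu step is needed.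
- Against it here: A6 is an aryl ester of an ionisation-prone, electron-rich α-aryl glycidic acid and must be made from a hindered phenol. The aryllithium can attack the epoxide or a second ester. The tri-acetal A7 again needs acid at the end.
- Comparison: on convergence and on the number of operations after the stereocentre is set it is the equal or the better of the chosen plan, and its stereocentre rests on known epoxide chemistry. The chosen plan is preferred because it sets C3 and both adjacent bonds catalytically from an achiral precursor and ends under buffered fluoride, the only deprotection conditions that suit this α-ketol.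

Key step: step 11

Assumption: the facial sense imposed by the binaphthyl hydrogen phosphate on this new electrophile cannot be predicted with confidence; the enantiomer of the acid that favours the R diol is fixed in a first screen and step 11 is written for it.

## Route

Step 1
Reactants: 1 2,4-dihydroxybenzaldehyde
Product: 2 2,4-dihydroxy-3,5-diiodobenzaldehyde
Conditions: NIS (2.1 equiv), AcOH, rt
Reagents that add atoms: N-iodosuccinimide, O=C1CCC(=O)N1I
Why: Electrophilic aromatic iodination: C3 and C5 are each ortho or para to both hydroxyls while C6 is meta to both, so two equivalents of NIS should stop at the 3,5-diiodide.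

Step 2
Reactants: 2 2,4-dihydroxy-3,5-diiodobenzaldehyde
Product: 3 2-hydroxy-3,5-diiodo-4-(triisopropylsilyloxy)benzaldehyde
Conditions: TIPSOTf (1.05 equiv), 2,6-lutidine, CH2Cl2, −78 to 0 °C
Reagents that add atoms: triisopropylsilyl trifluoromethanesulfonate, CC(C)[Si](OS(=O)(=O)C(F)(F)F)(C(C)C)C(C)C
Why: Selective O-silylation: the 4-OH is the more acidic phenol and is not tied up in the hydrogen bond to the formyl oxygen, so one equivalent of silyl triflate at low temperature should silylate it alone; a silyl ether at this oxygen (later O7) allows a fluoride-only end game.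

Step 3
Reactants: 3 2-hydroxy-3,5-diiodo-4-(triisopropylsilyloxy)benzaldehyde, 4 tributyl(3-methylbut-2-enyl)stannane
Product: 5 2-hydroxy-3,5-bis(3-methylbut-2-enyl)-4-(triisopropylsilyloxy)benzaldehyde
Conditions: 4 (2.6 equiv), Pd(PPh3)4 (10 mol%), DMF, 90 °C, degassed
Reagents that add atoms: none
Why: Twofold Stille coupling: oxidative addition of zerovalent palladium to each C–I bond, allyl transfer from tin and reductive elimination, which with prenylstannanes and this catalyst normally delivers the linear 3-methylbut-2-enyl group; the chelated phenol and the aldehyde are tolerated.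

Step 4
Reactants: 5 2-hydroxy-3,5-bis(3-methylbut-2-enyl)-4-(triisopropylsilyloxy)benzaldehyde
Product: 6 2-(tert-butyldimethylsilyloxy)-3,5-bis(3-methylbut-2-enyl)-4-(triisopropylsilyloxy)benzaldehyde
Conditions: TBSOTf (1.3 equiv), 2,6-lutidine, CH2Cl2, 0 °C
Reagents that add atoms: tert-butyldimethylsilyl trifluoromethanesulfonate, CC(C)(C)[Si](C)(C)OS(=O)(=O)C(F)(F)F
Why: Silylation of the hydrogen-bonded, hindered 2-OH needs the silyl triflate; the aldehyde has no α-hydrogen, so no silyl enol ether can form.

Step 5
Reactants: 1 2,4-dihydroxybenzaldehyde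
Product: 7 2,4-bis(triisopropylsilyloxy)benzaldehyde
Conditions: TIPSCl (2.4 equiv), imidazole (5 equiv), DMAP (cat.), DMF, rt to 40 °C
Reagents that add atoms: triisopropylsilyl chloride, CC(C)[Si](Cl)(C(C)C)C(C)C
Why: Standard bis-silylation of both phenols; gentle warming drives the chelated 2-OH to completion.

Step 6
Reactants: 7 2,4-bis(triisopropylsilyloxy)benzaldehyde
Product: 8 [2,4-bis(triisopropylsilyloxy)phenyl]methanol
Conditions: i-Bu2AlH (1.1 equiv), CH2Cl2, −78 °C; aq. potassium sodium tartrate
Reagents that add atoms: none
Why: 1,2-Reduction of the aldehyde by i-Bu2AlH at low temperature; the aluminium alkoxide is a poor nucleophile, which should prevent migration of the ortho silyl group from the phenolic to the benzylic oxygen.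

Step 7
Reactants: 8 [2,4-bis(triisopropylsilyloxy)phenyl]methanol
Product: 9 1-(chloromethyl)-2,4-bis(triisopropylsilyloxy)benzene
Conditions: SOCl2 (1.1 equiv), 2,6-lutidine (1.2 equiv), CH2Cl2, −20 to 0 °C; used crude at once
Reagents that add atoms: thionyl chloride, O=S(Cl)Cl
Why: Deoxychlorination through the chlorosulfite; the hindered base takes up HCl without being alkylated by the reactive electron-rich benzylic chloride, and the silyl ethers survive.

Step 8
Reactants: 9 1-(chloromethyl)-2,4-bis(triisopropylsilyloxy)benzene, 6 2-(tert-butyldimethylsilyloxy)-3,5-bis(3-methylbut-2-enyl)-4-(triisopropylsilyloxy)benzaldehyde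
Product: 11 2-[2,4-bis(triisopropylsilyloxy)phenyl]-1-[2-(tert-butyldimethylsilyloxy)-3,5-bis(3-methylbut-2-enyl)-4-(triisopropylsilyloxy)phenyl]ethan-1-ol (racemic), via benzylic zinc chloride 10 (not isolated)
Conditions: 9 (1.5 equiv), Mg turnings, ZnCl2, LiCl, THF, 25 °C; then 6, 0 °C to rt; aq. NH4Cl
Reagents that add atoms: none
Why: Magnesium insertion into the benzylic C–Cl bond with immediate transmetalation to zinc keeps Wurtz homocoupling and 1,4 oxygen-to-carbon silyl shift low, and the MgCl2 formed activates the aldehyde for 1,2-addition (Barbier/Grignard-type benzylation), forming the C3–C4 bond; the carbinol centre is formed as a racemate and is erased in step 9.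

Step 9
Reactants: 11 2-[2,4-bis(triisopropylsilyloxy)phenyl]-1-[2-(tert-butyldimethylsilyloxy)-3,5-bis(3-methylbut-2-enyl)-4-(triisopropylsilyloxy)phenyl]ethan-1-ol
Product: 12 2-[2,4-bis(triisopropylsilyloxy)phenyl]-1-[2-(tert-butyldimethylsilyloxy)-3,5-bis(3-methylbut-2-enyl)-4-(triisopropylsilyloxy)phenyl]ethan-1-one
Conditions: Dess–Martin periodinane (1.3 equiv), NaHCO3, CH2Cl2, 0 °C to rt
Reagents that add atoms: none
Why: Dess–Martin oxidation of the secondary alcohol under buffered, non-acidic conditions leaves the prenyl alkenes and all silyl ethers untouched.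

Step 10
Reactants: 12 2-[2,4-bis(triisopropylsilyloxy)phenyl]-1-[2-(tert-butyldimethylsilyloxy)-3,5-bis(3-methylbut-2-enyl)-4-(triisopropylsilyloxy)phenyl]ethan-1-one
Product: 13 2-[2,4-bis(triisopropylsilyloxy)phenyl]-1-[2-(tert-butyldimethylsilyloxy)-3,5-bis(3-methylbut-2-enyl)-4-(triisopropylsilyloxy)phenyl]-2-diazoethan-1-one
Conditions: p-ABSA (1.5 equiv), DBU (1.5 equiv), MeCN, 0 °C, dark
Reagents that add atoms: 4-acetamidobenzenesulfonyl azide, CC(=O)Nc1ccc(cc1)S(=O)(=O)N=[N+]=[N-]
Why: Regitz diazo transfer: DBU generates the benzylic enolate of the deoxybenzoin, which attacks the terminal nitrogen of the sulfonyl azide and expels the sulfonamide; low temperature and a short reaction time limit transfer of the O1 silyl group to the enolate oxygen.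

Step 11
Reactants: 13 2-[2,4-bis(triisopropylsilyloxy)phenyl]-1-[2-(tert-butyldimethylsilyloxy)-3,5-bis(3-methylbut-2-enyl)-4-(triisopropylsilyloxy)phenyl]-2-diazoethan-1-one, 14 formaldehyde
Product: 15 (2R)-2-[2,4-bis(triisopropylsilyloxy)phenyl]-1-[2-(tert-butyldimethylsilyloxy)-3,5-bis(3-methylbut-2-enyl)-4-(triisopropylsilyloxy)phenyl]-2,3-dihydroxypropan-1-one
Conditions: Rh2(OAc)4 (2 mol%), 3,3'-bis(2,4,6-triisopropylphenyl)-1,1'-binaphthyl-2,2'-diyl hydrogen phosphate (10 mol%, whichever enantiomer gives 15), H2O (2 equiv), 14 (monomeric, methanol-free, about 1 M in THF from cracked paraformaldehyde, 5 equiv), CH2Cl2, −20 °C, slow addition of 13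
Reagents that add atoms: water, O
Why: Proposed new method: Rh2(OAc)4 converts 13 into a donor–acceptor carbene at C3, water adds to it to give a protic oxonium ylide (equivalently its rhodium-associated enol), and this nucleophile attacks through C3 the formaldehyde that is hydrogen-bonded to the chiral phosphoric acid, so that C3–O and C2–C3 form in one operation. The closest known reaction type is the Rh2(OAc)4/chiral phosphoric acid three-component coupling of aryl diazo carbonyl compounds with water or alcohols and aryl aldehydes or imines; formaldehyde as the trapping partner and an α-diazo deoxybenzoin as the carbene source are the extensions. No ring is closed, so no mode of cyclisation has to be controlled, and ring C is deliberately left open. The single new stereocentre C3 is set by the phosphoric acid, which binds the ylide hydroxyl and the aldehyde oxygen in a bifunctional transition state whose 2,4,6-triisopropylphenyl walls expose one face of the planar C3 nucleophile; the substrate has no other stereocentre to bias the outcome. Chemoselectivity for water over every other heteroatom is secured by the exclusive use of silyl ethers (hindered, weakly basic oxygens and no free O–H), and methanol-free formaldehyde keeps a competing alcohol out. Trapping must outrun the 1,2-proton shift to the simple O–H insertion product, which the small and highly electrophilic formaldehyde, its excess, the low temperature and the slow addition of 13 favour. Bond formation must occur at C3 and not at C4 of the enediol that full proton transfer would give, which is favoured because C4 is shielded by the O1 silyl ether and keeps its conjugation with ring A as the aroyl carbon. The bulky O1 and O2' silyl ethers also keep the carbene from intramolecular ylide formation and C–H insertion.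

Step 12
Reactants: 15 (2R)-2-[2,4-bis(triisopropylsilyloxy)phenyl]-1-[2-(tert-butyldimethylsilyloxy)-3,5-bis(3-methylbut-2-enyl)-4-(triisopropylsilyloxy)phenyl]-2,3-dihydroxypropan-1-one
Product: 16 (2R)-2-[2,4-bis(triisopropylsilyloxy)phenyl]-2,3-dihydroxy-1-[2-hydroxy-3,5-bis(3-methylbut-2-enyl)-4-(triisopropylsilyloxy)phenyl]propan-1-one
Conditions: TBAF (1.05 equiv), AcOH (1.05 equiv), THF, −20 to 0 °C
Reagents that add atoms: none
Why: Chemoselective fluoride desilylation: the O1 silyl ether is the only tert-butyldimethylsilyl group and sits on an acyl-conjugated, better leaving phenoxide, so one equivalent of acetic acid-buffered fluoride should cleave it ahead of the triisopropylsilyl ethers; the buffer suppresses retro-aldol loss of formaldehyde and acyloin shift.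

Step 13
Reactants: 16 (2R)-2-[2,4-bis(triisopropylsilyloxy)phenyl]-2,3-dihydroxy-1-[2-hydroxy-3,5-bis(3-methylbut-2-enyl)-4-(triisopropylsilyloxy)phenyl]propan-1-one
Product: 17 (3R)-3-[2,4-bis(triisopropylsilyloxy)phenyl]-3-hydroxy-6,8-bis(3-methylbut-2-enyl)-7-(triisopropylsilyloxy)chroman-4-one
Conditions: PPh3 (1.5 equiv), DIAD (1.5 equiv), THF (0.01 M), 0 °C to rt
Reagents that add atoms: none
Why: Intramolecular Mitsunobu etherification: the O1 phenol, the most acidic OH, protonates the betaine and its phenoxide displaces the activated primary oxygen at C2 in a 6-exo-tet closure; C3 is not a reacting centre, so its R configuration is kept, and the 2'-oxygen is still silylated so no five-membered ether can form.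

Step 14
Reactants: 17 (3R)-3-[2,4-bis(triisopropylsilyloxy)phenyl]-3-hydroxy-6,8-bis(3-methylbut-2-enyl)-7-(triisopropylsilyloxy)chroman-4-one
Product: 18 (3R)-3-(2,4-dihydroxyphenyl)-3,7-dihydroxy-6,8-bis(3-methylbut-2-enyl)chroman-4-one
Conditions: TBAF (4 equiv), AcOH (4 equiv), THF, 0 °C to rt
Reagents that add atoms: none
Why: Fluoride cleavage of the three aryl triisopropylsilyl ethers under acetic acid buffering avoids both acid (dehydration to the isoflavone, prenyl cyclisation) and free phenoxide base (acyloin shift), and C3 is untouched.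

## Compound list

1 | 2,4-dihydroxybenzaldehyde | O=Cc1ccc(O)cc1O | starting material
2 | 2,4-dihydroxy-3,5-diiodobenzaldehyde | O=Cc1cc(I)c(O)c(I)c1O | intermediate
3 | 2-hydroxy-3,5-diiodo-4-(triisopropylsilyloxy)benzaldehyde | O=Cc1cc(I)c(O[Si](C(C)C)(C(C)C)C(C)C)c(I)c1O | intermediate
4 | tributyl(3-methylbut-2-enyl)stannane | CC(C)=CC[Sn](CCCC)(CCCC)CCCC | starting material
5 | 2-hydroxy-3,5-bis(3-methylbut-2-enyl)-4-(triisopropylsilyloxy)benzaldehyde | O=Cc1cc(CC=C(C)C)c(O[Si](C(C)C)(C(C)C)C(C)C)c(CC=C(C)C)c1O | intermediate
6 | 2-(tert-butyldimethylsilyloxy)-3,5-bis(3-methylbut-2-enyl)-4-(triisopropylsilyloxy)benzaldehyde | O=Cc1cc(CC=C(C)C)c(O[Si](C(C)C)(C(C)C)C(C)C)c(CC=C(C)C)c1O[Si](C)(C)C(C)(C)C | intermediate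
7 | 2,4-bis(triisopropylsilyloxy)benzaldehyde | O=Cc1ccc(O[Si](C(C)C)(C(C)C)C(C)C)cc1O[Si](C(C)C)(C(C)C)C(C)C | intermediate
8 | [2,4-bis(triisopropylsilyloxy)phenyl]methanol | OCc1ccc(O[Si](C(C)C)(C(C)C)C(C)C)cc1O[Si](C(C)C)(C(C)C)C(C)C | intermediate
9 | 1-(chloromethyl)-2,4-bis(triisopropylsilyloxy)benzene | ClCc1ccc(O[Si](C(C)C)(C(C)C)C(C)C)cc1O[Si](C(C)C)(C(C)C)C(C)C | intermediate
10 | [2,4-bis(triisopropylsilyloxy)benzyl]zinc chloride | Cl[Zn]Cc1ccc(O[Si](C(C)C)(C(C)C)C(C)C)cc1O[Si](C(C)C)(C(C)C)C(C)C | intermediate (not isolated)
11 | 2-[2,4-bis(triisopropylsilyloxy)phenyl]-1-[2-(tert-butyldimethylsilyloxy)-3,5-bis(3-methylbut-2-enyl)-4-(triisopropylsilyloxy)phenyl]ethan-1-ol (racemic) | OC(Cc1ccc(O[Si](C(C)C)(C(C)C)C(C)C)cc1O[Si](C(C)C)(C(C)C)C(C)C)c1cc(CC=C(C)C)c(O[Si](C(C)C)(C(C)C)C(C)C)c(CC=C(C)C)c1O[Si](C)(C)C(C)(C)C | intermediate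
12 | 2-[2,4-bis(triisopropylsilyloxy)phenyl]-1-[2-(tert-butyldimethylsilyloxy)-3,5-bis(3-methylbut-2-enyl)-4-(triisopropylsilyloxy)phenyl]ethan-1-one | O=C(Cc1ccc(O[Si](C(C)C)(C(C)C)C(C)C)cc1O[Si](C(C)C)(C(C)C)C(C)C)c1cc(CC=C(C)C)c(O[Si](C(C)C)(C(C)C)C(C)C)c(CC=C(C)C)c1O[Si](C)(C)C(C)(C)C | intermediate
13 | 2-[2,4-bis(triisopropylsilyloxy)phenyl]-1-[2-(tert-butyldimethylsilyloxy)-3,5-bis(3-methylbut-2-enyl)-4-(triisopropylsilyloxy)phenyl]-2-diazoethan-1-one | [N-]=[N+]=C(C(=O)c1cc(CC=C(C)C)c(O[Si](C(C)C)(C(C)C)C(C)C)c(CC=C(C)C)c1O[Si](C)(C)C(C)(C)C)c1ccc(O[Si](C(C)C)(C(C)C)C(C)C)cc1O[Si](C(C)C)(C(C)C)C(C)C | intermediate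
14 | formaldehyde | C=O | starting material
15 | (2R)-2-[2,4-bis(triisopropylsilyloxy)phenyl]-1-[2-(tert-butyldimethylsilyloxy)-3,5-bis(3-methylbut-2-enyl)-4-(triisopropylsilyloxy)phenyl]-2,3-dihydroxypropan-1-one | OC[C@](O)(c1ccc(O[Si](C(C)C)(C(C)C)C(C)C)cc1O[Si](C(C)C)(C(C)C)C(C)C)C(=O)c1cc(CC=C(C)C)c(O[Si](C(C)C)(C(C)C)C(C)C)c(CC=C(C)C)c1O[Si](C)(C)C(C)(C)C | intermediate
16 | (2R)-2-[2,4-bis(triisopropylsilyloxy)phenyl]-2,3-dihydroxy-1-[2-hydroxy-3,5-bis(3-methylbut-2-enyl)-4-(triisopropylsilyloxy)phenyl]propan-1-one | OC[C@](O)(c1ccc(O[Si](C(C)C)(C(C)C)C(C)C)cc1O[Si](C(C)C)(C(C)C)C(C)C)C(=O)c1cc(CC=C(C)C)c(O[Si](C(C)C)(C(C)C)C(C)C)c(CC=C(C)C)c1O | intermediate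
17 | (3R)-3-[2,4-bis(triisopropylsilyloxy)phenyl]-3-hydroxy-6,8-bis(3-methylbut-2-enyl)-7-(triisopropylsilyloxy)chroman-4-one | CC(C)=CCc1cc2c(c(CC=C(C)C)c1O[Si](C(C)C)(C(C)C)C(C)C)OC[C@](O)(c1ccc(O[Si](C(C)C)(C(C)C)C(C)C)cc1O[Si](C(C)C)(C(C)C)C(C)C)C2=O | intermediate
18 | (3R)-3-(2,4-dihydroxyphenyl)-3,7-dihydroxy-6,8-bis(3-methylbut-2-enyl)chroman-4-one | CC(C)=CCc1cc2c(c(CC=C(C)C)c1O)OC[C@](O)(c1ccc(O)cc1O)C2=O | target

## Step count and least certain steps

Total: 14 steps. Longest linear sequence: 11 steps (steps 1–4 and 8–14); the ring B branch (steps 5–7) joins at step 8.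

Step 11 (key step, new method). Three things may go wrong:
- proton transfer within the ylide may outrun capture by formaldehyde, giving plain O–H insertion with no C2–C3 bond;
- the small, weakly bound electrophile may be delivered with poor facial selectivity;
- the symmetrical enediol may form and react through C4, scrambling the regiochemistry.

The fallback uses known chemistry and sets out from 12. α-Methylenation with CH2(NMe2)2 and Ac2O should give 2-[2,4-bis(triisopropylsilyloxy)phenyl]-1-[2-(tert-butyldimethylsilyloxy)-3,5-bis(3-methylbut-2-enyl)-4-(triisopropylsilyloxy)phenyl]prop-2-en-1-one F1. One equivalent of acetic acid-buffered TBAF should free O1, which adds to the enone in an oxa-Michael closure to racemic 3-[2,4-bis(triisopropylsilyloxy)phenyl]-6,8-bis(3-methylbut-2-enyl)-7-(triisopropylsilyloxy)chroman-4-one F2. Deprotonation at C3 with NaN(SiMe3)2 at −78 °C and reagent-controlled hydroxylation of the enolate with an enantiopure (camphorsulfonyl)oxaziridine then returns to the route at 17.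

Step 12. Fluoride may also attack the unhindered 4'-O silyl ether, or its basicity may start retro-aldol cleavage of the diol. The fallback sets out from 15 and joins desilylation and ring closure. Selective mesylation of the primary hydroxyl (MsCl, 2,4,6-collidine) should give (2R)-2-[2,4-bis(triisopropylsilyloxy)phenyl]-3-[2-(tert-butyldimethylsilyloxy)-3,5-bis(3-methylbut-2-enyl)-4-(triisopropylsilyloxy)phenyl]-2-hydroxy-3-oxopropyl methanesulfonate F3. CsF in DMF at 0 °C then frees the O1 phenoxide, which displaces the sulfonate at once (intramolecular Williamson closure) and returns to the route at 17. Any material that has also lost a ring B silyl group converges on 18 in step 14.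

Step 10. The enolate may take the silyl group from O1 in a 1,5 oxygen-to-oxygen shift, or transfer to the hindered benzylic position may stall. The fallback changes the order of events and sets out from 5. After deprotonation of O1–H with i-PrMgCl, addition of 10 should give 2-[2,4-bis(triisopropylsilyloxy)phenyl]-1-[2-hydroxy-3,5-bis(3-methylbut-2-enyl)-4-(triisopropylsilyloxy)phenyl]ethan-1-ol F4. MnO2 should oxidise the benzylic alcohol to 2-[2,4-bis(triisopropylsilyloxy)phenyl]-1-[2-hydroxy-3,5-bis(3-methylbut-2-enyl)-4-(triisopropylsilyloxy)phenyl]ethan-1-one F5. Diazo transfer with p-ABSA and excess DBU should give 2-[2,4-bis(triisopropylsilyloxy)phenyl]-2-diazo-1-[2-hydroxy-3,5-bis(3-methylbut-2-enyl)-4-(triisopropylsilyloxy)phenyl]ethan-1-one F6. Silylation with TBSCl and imidazole then returns to the route at 13, so that no enolate ever sits beside an O1–Si bond.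

Step 8. Homocoupling during metal insertion into the electron-rich benzylic chloride, or silyl migration to the new alkoxide, may erode the addition. The fallback sets out from 9 and avoids a benzylic organometallic made from the halide. PhSO2Na should give 1-[(phenylsulfonyl)methyl]-2,4-bis(triisopropylsilyloxy)benzene F7. Its lithium anion (n-BuLi, −78 °C) adds to 6 to give 2-[2,4-bis(triisopropylsilyloxy)phenyl]-1-[2-(tert-butyldimethylsilyloxy)-3,5-bis(3-methylbut-2-enyl)-4-(triisopropylsilyloxy)phenyl]-2-(phenylsulfonyl)ethan-1-ol F8. Dess–Martin oxidation gives 2-[2,4-bis(triisopropylsilyloxy)phenyl]-1-[2-(tert-butyldimethylsilyloxy)-3,5-bis(3-methylbut-2-enyl)-4-(triisopropylsilyloxy)phenyl]-2-(phenylsulfonyl)ethan-1-one F9. Reductive desulfonylation with SmI2 in THF/MeOH returns to the route at 12.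

Step 3. Allyl transposition during transfer from tin (branched 1,1-dimethylallyl product), slow coupling at the iodide between two oxygens, or protodeiodination may lower the outcome. The fallback sets out from 3. Stille coupling with allyltributylstannane, which has no regiochemical ambiguity, should give 2-hydroxy-3,5-bis(prop-2-enyl)-4-(triisopropylsilyloxy)benzaldehyde F10. Cross-metathesis with excess 2-methylbut-2-ene and the second-generation Grubbs catalyst then returns to the route at 5.

## Further compounds

F1 | step 11 | 2-[2,4-bis(triisopropylsilyloxy)phenyl]-1-[2-(tert-butyldimethylsilyloxy)-3,5-bis(3-methylbut-2-enyl)-4-(triisopropylsilyloxy)phenyl]prop-2-en-1-one | C=C(c1ccc(O[Si](C(C)C)(C(C)C)C(C)C)cc1O[Si](C(C)C)(C(C)C)C(C)C)C(=O)c1cc(CC=C(C)C)c(O[Si](C(C)C)(C(C)C)C(C)C)c(CC=C(C)C)c1O[Si](C)(C)C(C)(C)C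
F2 | step 11 | 3-[2,4-bis(triisopropylsilyloxy)phenyl]-6,8-bis(3-methylbut-2-enyl)-7-(triisopropylsilyloxy)chroman-4-one (racemic) | CC(C)=CCc1cc2c(c(CC=C(C)C)c1O[Si](C(C)C)(C(C)C)C(C)C)OCC(c1ccc(O[Si](C(C)C)(C(C)C)C(C)C)cc1O[Si](C(C)C)(C(C)C)C(C)C)C2=O
F3 | step 12 | (2R)-2-[2,4-bis(triisopropylsilyloxy)phenyl]-3-[2-(tert-butyldimethylsilyloxy)-3,5-bis(3-methylbut-2-enyl)-4-(triisopropylsilyloxy)phenyl]-2-hydroxy-3-oxopropyl methanesulfonate | CS(=O)(=O)OC[C@](O)(c1ccc(O[Si](C(C)C)(C(C)C)C(C)C)cc1O[Si](C(C)C)(C(C)C)C(C)C)C(=O)c1cc(CC=C(C)C)c(O[Si](C(C)C)(C(C)C)C(C)C)c(CC=C(C)C)c1O[Si](C)(C)C(C)(C)C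
F4 | step 10 | 2-[2,4-bis(triisopropylsilyloxy)phenyl]-1-[2-hydroxy-3,5-bis(3-methylbut-2-enyl)-4-(triisopropylsilyloxy)phenyl]ethan-1-ol (racemic) | OC(Cc1ccc(O[Si](C(C)C)(C(C)C)C(C)C)cc1O[Si](C(C)C)(C(C)C)C(C)C)c1cc(CC=C(C)C)c(O[Si](C(C)C)(C(C)C)C(C)C)c(CC=C(C)C)c1O
F5 | step 10 | 2-[2,4-bis(triisopropylsilyloxy)phenyl]-1-[2-hydroxy-3,5-bis(3-methylbut-2-enyl)-4-(triisopropylsilyloxy)phenyl]ethan-1-one | O=C(Cc1ccc(O[Si](C(C)C)(C(C)C)C(C)C)cc1O[Si](C(C)C)(C(C)C)C(C)C)c1cc(CC=C(C)C)c(O[Si](C(C)C)(C(C)C)C(C)C)c(CC=C(C)C)c1O
F6 | step 10 | 2-[2,4-bis(triisopropylsilyloxy)phenyl]-2-diazo-1-[2-hydroxy-3,5-bis(3-methylbut-2-enyl)-4-(triisopropylsilyloxy)phenyl]ethan-1-one | [N-]=[N+]=C(C(=O)c1cc(CC=C(C)C)c(O[Si](C(C)C)(C(C)C)C(C)C)c(CC=C(C)C)c1O)c1ccc(O[Si](C(C)C)(C(C)C)C(C)C)cc1O[Si](C(C)C)(C(C)C)C(C)C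
F7 | step 8 | 1-[(phenylsulfonyl)methyl]-2,4-bis(triisopropylsilyloxy)benzene | O=S(=O)(Cc1ccc(O[Si](C(C)C)(C(C)C)C(C)C)cc1O[Si](C(C)C)(C(C)C)C(C)C)c1ccccc1
F8 | step 8 | 2-[2,4-bis(triisopropylsilyloxy)phenyl]-1-[2-(tert-butyldimethylsilyloxy)-3,5-bis(3-methylbut-2-enyl)-4-(triisopropylsilyloxy)phenyl]-2-(phenylsulfonyl)ethan-1-ol (mixture of diastereomers) | OC(C(c1ccc(O[Si](C(C)C)(C(C)C)C(C)C)cc1O[Si](C(C)C)(C(C)C)C(C)C)S(=O)(=O)c1ccccc1)c1cc(CC=C(C)C)c(O[Si](C(C)C)(C(C)C)C(C)C)c(CC=C(C)C)c1O[Si](C)(C)C(C)(C)C
F9 | step 8 | 2-[2,4-bis(triisopropylsilyloxy)phenyl]-1-[2-(tert-butyldimethylsilyloxy)-3,5-bis(3-methylbut-2-enyl)-4-(triisopropylsilyloxy)phenyl]-2-(phenylsulfonyl)ethan-1-one (racemic) | O=C(C(c1ccc(O[Si](C(C)C)(C(C)C)C(C)C)cc1O[Si](C(C)C)(C(C)C)C(C)C)S(=O)(=O)c1ccccc1)c1cc(CC=C(C)C)c(O[Si](C(C)C)(C(C)C)C(C)C)c(CC=C(C)C)c1O[Si](C)(C)C(C)(C)C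
F10 | step 3 | 2-hydroxy-3,5-bis(prop-2-enyl)-4-(triisopropylsilyloxy)benzaldehyde | O=Cc1cc(CC=C)c(O[Si](C(C)C)(C(C)C)C(C)C)c(CC=C)c1O
A1 | alternative 1 | (3R)-3-{[2-bromo-5-(methoxymethoxy)-4,6-bis(3-methylbut-2-enyl)phenoxy]methyl}-3-hydroxy-6-(methoxymethoxy)-1-benzofuran-2(3H)-one | COCOc1ccc2c(c1)OC(=O)[C@]2(O)COc1c(Br)cc(CC=C(C)C)c(OCOC)c1CC=C(C)C
A2 | alternative 1 | (3R)-3-hydroxy-3-[2-hydroxy-4-(methoxymethoxy)phenyl]-7-(methoxymethoxy)-6,8-bis(3-methylbut-2-enyl)chroman-4-one | CC(C)=CCc1cc2c(c(CC=C(C)C)c1OCOC)OC[C@](O)(c1ccc(OCOC)cc1O)C2=O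
A3 | alternative 2 | 2,4-dibromo-3-(methoxymethoxy)-6-[(4-methylphenylsulfonyl)methyl]phenol | Cc1ccc(cc1)S(=O)(=O)Cc1cc(Br)c(OCOC)c(Br)c1O
A4 | alternative 2 | 2-[2,4-bis(methoxymethoxy)phenyl]-2-[(4-methoxybenzyl)oxy]acetyl chloride (racemic) | COc1ccc(COC(C(=O)Cl)c2ccc(OCOC)cc2OCOC)cc1
A5 | alternative 2 | (3R)-6,8-dibromo-3-[2,4-bis(methoxymethoxy)phenyl]-3-[(4-methoxybenzyl)oxy]-7-(methoxymethoxy)chroman-2-one | Brc1cc2c(c(Br)c1OCOC)OC(=O)[C@](OCc1ccc(OC)cc1)(c1ccc(OCOC)cc1OCOC)C2
A6 | alternative 3 | 2-bromo-5-(methoxymethoxy)-4,6-bis(3-methylbut-2-enyl)phenyl (2R)-2-[2,4-bis(methoxymethoxy)phenyl]oxirane-2-carboxylate | COCOc1ccc([C@@]2(CO2)C(=O)Oc2c(Br)cc(CC=C(C)C)c(OCOC)c2CC=C(C)C)c(OCOC)c1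
A7 | alternative 3 | (3R)-3-[2,4-bis(methoxymethoxy)phenyl]-3-hydroxy-7-(methoxymethoxy)-6,8-bis(3-methylbut-2-enyl)chroman-4-one | CC(C)=CCc1cc2c(c(CC=C(C)C)c1OCOC)OC[C@](O)(c1ccc(OCOC)cc1OCOC)C2=O
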